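How much target stands in the flask at the end of the run, and can more gas supply raise it by a useful margin?

substrate 20 mM; gas phase 7.6 mM (held); time 15 h

    gas phase ⇌ dissolved gas, rate k1*(csat - [dissolved gas]) (k1 = 1.73 × 10⁻⁴ s⁻¹, csat = 7.6 mM)
    substrate + dissolved gas → target (k2 = 0.0181 L mol⁻¹ s⁻¹)
    target → over-reaction product (k3 = 7.57 × 10⁻⁷ s⁻¹)
    2 dissolved gas → self-condensation product (k4 = 0.00261 L mol⁻¹ s⁻¹)

- gamma: doubling the saturation concentration of gas phase, all else as stated
- zeta: doubling the transfer coefficient of step 1, all else as stated

1. how much target there is at 15 h, in percent of the substrate charged
2. the change that raises the amount of target at 15 h, in percent of the substrate charged most ("none" if none brings more than 2 percentage points) (gamma / zeta / none)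
3. amount of target at 15 h, in percent of the substrate charged, after gamma

- a doubled species enters its step squared and goes two at a time
- at the start none of the gas is dissolved
- run time (flask): 15 h

I fold the flask into one number, N, the rate at which the charged substrate captures dissolved gas (rate constant times charge) divided by the transfer coefficient, a Damköhler number: N = 2.09. Time has dropped out. Since N is above one, substrate takes gas faster than transfer refills the liquid, and dissolved gas should start near saturation divided by one plus N, 2.46 mM. Taking dissolved gas as steady and S = 7.43, the rate constant times saturation times time, the fraction of substrate left is x = exp(N − S) = 0.482%, and that fraction stands at 0.5 at a halfway time of 3.51 h.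

One number is not enough. N omits self-condensation, which I neglect because at saturation its first-order rate is 0.229 of the transfer coefficient. Target formed at that halfway time also loses 3.13% by over-reaction, so I commit to 96.4%. Doubling saturation leaves N alone and halves the halfway time, giving 96.4%. My estimated gain from gamma is 0.003 percentage points, less than the margin, so I say none.

The forecast gives 95.5%, lower than mine, with none as best and 96.5% after gamma, on the ground that “the substrate is about 98% consumed”.

The simulation gives 95.7%, best none (gamma 1 point, zeta 0.83 points), and 96.7% after gamma.

In this flask at 1.50 h, with substrate at 84.9%, N scaled to that substrate puts dissolved gas at 2.74 mM, against 2.42 mM read. By 15.0 h substrate stood at 1.59%, above my x but below the margin, and the target step used dissolved gas at 0.18 of the self-condensation rate. In the neighbour flask with 50 mM of substrate, N is 5.23, the same rule leaves 11.1%, and that flask holds 11.2%.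

All constants were drawn at random within sensible limits; no experiment stands behind them.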